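At 80.0 min birch holds 2.8 % of E beside 12.5 % of G, while oak holds 20.5 % beside 22.8 %, so E over G stands higher in oak, the flask with more D. You asked for a quick number on these flasks:

all flasks: Z 0.050 M

| run | D | remark | time |
|---|---|---|---|
| birch | 0.041 M | run made earlier |  |
| oak | 0.13 M | run made earlier |  |
| spring | 0.0600 M |  | 2.0 h |
| dawn | 0.200 M |  | 2.0 h |
| dusk | 0.0750 M |  | 2.0 h |

- birch (time / min: E / %, G / %): 20.0: 0, 8.7; 40.0: 1.3, 12.3; 60.0: 2.4, 12.4; 80.0: 2.8, 12.5
- oak (time / min: E / %, G / %): 20.0: 4.2, 22.9; 40.0: 10.6, 26.1; 60.0: 15.7, 25.0; 80.0: 20.5, 22.8

(standard deviation of a reading: 0.3 percentage points)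

* which of these holds the largest part of the Z at the end of spring (E / Z / G)
* which of these holds the largest part of the Z at the end of dawn (E / Z / G)
* which of these holds the largest part of the Z at the end of dusk (E / Z / G)
* amount of E at the end of spring, in percent of the Z charged

- what was read earlier has a scatter of 0.3 percentage points, one standard deviation

Divide E by G, then by the charge of D and by the time. Birch then reads 0.0683 /M/min and oak 0.0865 /M/min, and birch's small E carries the scatter of 0.3 percentage points. Their mean, 0.0774 /M/min, is the ripening constant: E per G, per molar D charged, per minute. It treats G as pseudo-first-order, with the charge standing in for [D].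

For spring it gives E over G of 0.557 at 2.0 h. G is the rough step: interpolating the last readings on the charge of D gives about 14.7 %, though those readings belong to 80.0 min. So this reply's own figure for E is 8.19 %.

Your forecast has Z largest in spring, E in dawn and Z in dusk, with E at 5 % in spring, below this reply's figure. Its ground is that “E formation runs at about 0.01 per min”.

    Z + D ⇌ L + G (K = 6.90, k = 0.170 /M/min)
    2 D → Q (k = 0.0150 /M/min)
    G + D ⇌ L + E (K = 35.0, k = 0.130 /M/min)
    Z + G → X (k = 0.520 /M/min)

Spring ends with Z 29.5 %, G 15.1 % and E 8.30 %, and E over G stands at 0.551. Of the three species asked, Z leads there, E leads in dawn and Z leads in dusk, as forecast. A neighbour of spring charged with 0.15 M of D reverses the order of Z and E. For it the ripening constant gives E over G of 1.39, and the neighbour gives 1.78, with G at 17.8 %. After 2.00 h that neighbour holds E at 31.6 %, above Z at 8.55 %.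

Readings and results are simulated from invented constants; noise was put on by code.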